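The naphthalene is cut at the C4–C4a bond. C1 carries two aryl groups, ring A (through C8a) and the anisyl ring, but only ring A has a free ortho carbon para to an oxygen (C4a, para to the C7 oxygen), while N–C2=C3–N is an ene-urea that can be carried as an imidazol-2-one. An acid-induced Bradsher cyclodehydration of a racemic 5-(diarylmethyl)-4-formylimidazol-2-one (free N–H, catechol as benzyl ethers) should therefore form C4–C4a, close ring B and aromatise it by loss of water in one operation. Afterwards the cyclic urea is opened through its bis-Boc derivative, both amines are formylated and the benzyl ethers are hydrogenolysed.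

Key step: step 4

Remark: the diarylmethyl carbon is carried as a racemate (SMILES drawn without a descriptor); it and the transient carbinol carbon of step 4 become sp2 on aromatisation, and the target is achiral.

Step 1
Reactants: 1 4-bromoanisole; 2 3,4-bis(benzyloxy)benzaldehyde
Product: 4 rac-[3,4-bis(benzyloxy)phenyl](4-methoxyphenyl)methanol, via 4-methoxyphenylmagnesium bromide 3 (not isolated)
Conditions: Mg, I2 (cat.), THF, reflux; then 2, THF, 0 °C → rt; H2O quench, aq NH4Cl work-up
Reagents that add atoms: none
Why: Grignard addition of the aryl nucleophile to the aldehyde should give the diaryl carbinol; the new stereocentre forms without control (racemate), which is immaterial because this carbon becomes sp2 (C1) in step 4.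

Step 2
Reactants: 4 rac-[3,4-bis(benzyloxy)phenyl](4-methoxyphenyl)methanol; 5 1,3-dihydro-2H-imidazol-2-one
Product: 6 rac-4-{[3,4-bis(benzyloxy)phenyl](4-methoxyphenyl)methyl}-1,3-dihydro-2H-imidazol-2-one
Conditions: 5 (3 equiv), TsOH·H2O (5 mol %), HFIP, rt
Reagents that add atoms: none
Why: In this dehydrative Friedel–Crafts alkylation the doubly donor-stabilised benzhydryl cation should form under mild acid in HFIP and be captured at the enamide-type C4 of the imidazolone, which is far more nucleophilic than the alkoxyarenes; capture at N or O is reversible and drains to the C-alkylated product, and the excess of 5 holds back a second alkylation at C5.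

Step 3
Reactants: 6 rac-4-{[3,4-bis(benzyloxy)phenyl](4-methoxyphenyl)methyl}-1,3-dihydro-2H-imidazol-2-one
Product: 8 rac-5-{[3,4-bis(benzyloxy)phenyl](4-methoxyphenyl)methyl}-2-oxo-2,3-dihydro-1H-imidazole-4-carbaldehyde, via iminium chloride 7 (not isolated)
Conditions: (chloromethylene)dimethyliminium chloride (1.5 equiv), DMF, 0 °C → rt; then aq NaOAc, rt
Reagents that add atoms: (chloromethylene)dimethyliminium chloride, C[N+](C)=CCl.[Cl-]; water, O
Why: Vilsmeier–Haack formylation should occur at C5, the only free ene-urea carbon and by far the most nucleophilic site, and the preformed chloroiminium salt avoids POCl3 and with it conversion of the urea into a 2-chloroimidazole; aqueous acetate then hydrolyses the iminium salt and any N-bound amidinium groups.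

Step 4
Reactants: 8 rac-5-{[3,4-bis(benzyloxy)phenyl](4-methoxyphenyl)methyl}-2-oxo-2,3-dihydro-1H-imidazole-4-carbaldehyde
Product: 10 6,7-bis(benzyloxy)-4-(4-methoxyphenyl)-1,3-dihydro-2H-naphtho[2,3-d]imidazol-2-one, via ring-closed carbinol 9 (not isolated)
Conditions: TFA/CH2Cl2 (1:1), 0.02 M, argon, 0 °C → rt (40 °C if slow)
Reagents that add atoms: none
Why: TFA protonates the formyl oxygen, and the free ortho carbon of the dibenzyloxyphenyl ring that lies para to a benzyloxy group (the future C4a) attacks the activated formyl carbon (C4) in an intramolecular electrophilic aromatic substitution to give carbinol 9. The carbinol then ionises to a cation stabilised by ring A and the ene-urea nitrogen, and loss of the doubly benzylic C1 hydrogen aromatises ring B, so no oxidant is needed. The closest known reactions are Bradsher cyclodehydrations of ortho-acyl diarylmethanes and the analogous closures of 2-benzyl-3-formyl heteroarenes to benzo-fused heteroarenes, with Combes-type cyclisations showing that a protonated vinylogous amide carbonyl is electrophilic enough for an arene. Ring B closes in a 6-exo-trig mode, the arene carbon adding to a C=O that is exocyclic to the new ring. Both sp3 carbons (C1 and the carbinol carbon of 9) end as sp2, so no stereocentre has to be controlled. The step must choose ring A over the anisyl ring and C4a over the carbon between the ring substituents: the anisyl ortho carbons are meta to their methoxy group, and only C4a is both para to an oxygen and unhindered, while TFA at room temperature should leave the benzyl ethers intact.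

Step 5
Reactants: 10 6,7-bis(benzyloxy)-4-(4-methoxyphenyl)-1,3-dihydro-2H-naphtho[2,3-d]imidazol-2-one
Product: 12 di-tert-butyl [6,7-bis(benzyloxy)-1-(4-methoxyphenyl)naphthalene-2,3-diyl]biscarbamate, via bis-Boc urea 11 (not isolated)
Conditions: Boc2O (3 equiv), DMAP (0.2 equiv), THF/DMF, rt; then LiOH·H2O (6 equiv), H2O, 0 °C → rt
Reagents that add atoms: di-tert-butyl dicarbonate, CC(C)(C)OC(=O)OC(=O)OC(C)(C)C
Why: Acylating both urea nitrogens makes the ring carbonyl imide-like, so hydroxide should add there and not at the hindered tert-butyl carbamates, the ring opens and the carbamic acid loses CO2 to leave two NHBoc groups (Boc-activated hydrolysis, as for N-Boc lactams and cyclic ureas); any extra Boc group picked up from residual Boc2O is harmless because step 6 removes them all.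

Step 6
Reactants: 12 di-tert-butyl [6,7-bis(benzyloxy)-1-(4-methoxyphenyl)naphthalene-2,3-diyl]biscarbamate
Product: 14 N,N'-[6,7-bis(benzyloxy)-1-(4-methoxyphenyl)naphthalene-2,3-diyl]diformamide, via diamine dihydrochloride 13 (not isolated)
Conditions: HCl (4 M in dioxane, 6 equiv), CH2Cl2, rt, argon; then pyridine (12 equiv), acetic formic anhydride (preformed from HCO2H/Ac2O, 5 equiv), −10 → 0 °C
Reagents that add atoms: acetic formic anhydride, CC(=O)OC=O
Why: Acidolysis of the tert-butyl carbamates gives the air-sensitive diamine as its salt, which pyridine releases in the same flask for immediate N-formylation by the mixed anhydride; at low temperature in a basic medium both amines should be formylated before a mono-formamide can close to a naphthimidazole.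

Step 7
Reactants: 14 N,N'-[6,7-bis(benzyloxy)-1-(4-methoxyphenyl)naphthalene-2,3-diyl]diformamide
Product: 15 melanocin E
Conditions: H2 (1 atm), 10% Pd/C, THF/MeOH, rt; filtration under argon
Reagents that add atoms: none
Why: Hydrogenolysis of the two benzyl aryl ethers should leave the methyl ether, the formamides and the naphthalene untouched, and needs only filtration and evaporation, which suits the oxidation-prone catechol.

Compound list
1 | 4-bromoanisole | COc1ccc(Br)cc1 | starting material
2 | 3,4-bis(benzyloxy)benzaldehyde | O=Cc1ccc(OCc2ccccc2)c(OCc2ccccc2)c1 | starting material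
3 | 4-methoxyphenylmagnesium bromide | COc1ccc([Mg]Br)cc1 | intermediate (not isolated)
4 | rac-[3,4-bis(benzyloxy)phenyl](4-methoxyphenyl)methanol | COc1ccc(cc1)C(O)c1ccc(OCc2ccccc2)c(OCc2ccccc2)c1 | intermediate
5 | 1,3-dihydro-2H-imidazol-2-one | O=C1NC=CN1 | starting material
6 | rac-4-{[3,4-bis(benzyloxy)phenyl](4-methoxyphenyl)methyl}-1,3-dihydro-2H-imidazol-2-one | COc1ccc(cc1)C(C1=CNC(=O)N1)c1ccc(OCc2ccccc2)c(OCc2ccccc2)c1 | intermediate
7 | rac-N-[(5-{[3,4-bis(benzyloxy)phenyl](4-methoxyphenyl)methyl}-2-oxo-2,3-dihydro-1H-imidazol-4-yl)methylidene]-N-methylmethanaminium chloride | COc1ccc(cc1)C(C1=C(C=[N+](C)C)NC(=O)N1)c1ccc(OCc2ccccc2)c(OCc2ccccc2)c1.[Cl-] | intermediate (not isolated)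
8 | rac-5-{[3,4-bis(benzyloxy)phenyl](4-methoxyphenyl)methyl}-2-oxo-2,3-dihydro-1H-imidazole-4-carbaldehyde | COc1ccc(cc1)C(C1=C(C=O)NC(=O)N1)c1ccc(OCc2ccccc2)c(OCc2ccccc2)c1 | intermediate (key-step precursor)
9 | 6,7-bis(benzyloxy)-9-hydroxy-4-(4-methoxyphenyl)-1,3,4,9-tetrahydro-2H-naphtho[2,3-d]imidazol-2-one (racemic; both diastereomers) | COc1ccc(cc1)C1C2=C(NC(=O)N2)C(O)c2cc(OCc3ccccc3)c(OCc3ccccc3)cc12 | intermediate (not isolated)
10 | 6,7-bis(benzyloxy)-4-(4-methoxyphenyl)-1,3-dihydro-2H-naphtho[2,3-d]imidazol-2-one | COc1ccc(cc1)-c1c2NC(=O)Nc2cc2cc(OCc3ccccc3)c(OCc3ccccc3)cc12 | intermediate (key-step product)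
11 | di-tert-butyl 6,7-bis(benzyloxy)-4-(4-methoxyphenyl)-2-oxo-2H-naphtho[2,3-d]imidazole-1,3-dicarboxylate | COc1ccc(cc1)-c1c2N(C(=O)OC(C)(C)C)C(=O)N(C(=O)OC(C)(C)C)c2cc2cc(OCc3ccccc3)c(OCc3ccccc3)cc12 | intermediate (not isolated)
12 | di-tert-butyl [6,7-bis(benzyloxy)-1-(4-methoxyphenyl)naphthalene-2,3-diyl]biscarbamate | COc1ccc(cc1)-c1c(NC(=O)OC(C)(C)C)c(NC(=O)OC(C)(C)C)cc2cc(OCc3ccccc3)c(OCc3ccccc3)cc12 | intermediate
13 | 6,7-bis(benzyloxy)-1-(4-methoxyphenyl)naphthalene-2,3-diamine dihydrochloride | COc1ccc(cc1)-c1c(N)c(N)cc2cc(OCc3ccccc3)c(OCc3ccccc3)cc12.Cl.Cl | intermediate (not isolated)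
14 | N,N'-[6,7-bis(benzyloxy)-1-(4-methoxyphenyl)naphthalene-2,3-diyl]diformamide | COc1ccc(cc1)-c1c(NC=O)c(NC=O)cc2cc(OCc3ccccc3)c(OCc3ccccc3)cc12 | intermediate
15 | melanocin E, N,N'-[6,7-dihydroxy-1-(4-methoxyphenyl)naphthalene-2,3-diyl]diformamide | COc1ccc(-c2c(NC=O)c(NC=O)cc3cc(O)c(O)cc23)cc1 | target

Total step count: 7. Longest linear sequence: 7 steps (from 1 or 2 to 15; 5 enters in step 2).

Steps most likely to fail

Step 4. The ring closure may stall because the protonated formyl group, as part of a vinylogous urea, is a weak electrophile, and forcing it with stronger acid may strip benzyl groups. The fallback sets out from 8 and changes the oxidation level of the electrophile. NaBH4 (MeOH/THF, 0 °C) should reduce the aldehyde to rac-4-{[3,4-bis(benzyloxy)phenyl](4-methoxyphenyl)methyl}-5-(hydroxymethyl)-1,3-dihydro-2H-imidazol-2-one F1. Catalytic TsOH·H2O in HFIP at rt then ionises this carbinol to a much more electrophilic azafulvenium ion, which alkylates the same ring A carbon (Friedel–Crafts cyclialkylation) to give rac-6,7-bis(benzyloxy)-4-(4-methoxyphenyl)-1,3,4,9-tetrahydro-2H-naphtho[2,3-d]imidazol-2-one F2. Dehydrogenation of the doubly benzylic positions with DDQ (dioxane, rt) comes back to the route at 10.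

Step 2. The cation may be captured at nitrogen, a second alkylation may occur at C5, or the imidazolone may self-condense under acid. The fallback sets out from 5 and uses the established Friedel–Crafts acylation of imidazol-2-ones. 4-Methoxybenzoyl chloride with AlCl3 in nitrobenzene at 60 °C should give 4-(4-methoxybenzoyl)-1,3-dihydro-2H-imidazol-2-one F3. An excess of [3,4-bis(benzyloxy)phenyl]magnesium bromide F4 (from commercial 4-bromo-1,2-bis(benzyloxy)benzene and Mg in THF; two equivalents are consumed by the N–H groups) adds to the ketone to give rac-4-{[3,4-bis(benzyloxy)phenyl](hydroxy)(4-methoxyphenyl)methyl}-1,3-dihydro-2H-imidazol-2-one F5. Ionic hydrogenation of this tertiary carbinol (Et3SiH, TFA, CH2Cl2, 0 °C) comes back to the route at 6.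

Step 5. Acylation of the hindered nitrogen next to the anisyl group may stay incomplete, or hydroxide may attack the Boc carbonyls and return the urea. The fallback sets out from 10 and drops the activation. Direct alkaline hydrolysis (Ba(OH)2·8H2O, ethylene glycol/H2O, 150 °C, sealed vessel, argon) should give 6,7-bis(benzyloxy)-1-(4-methoxyphenyl)naphthalene-2,3-diamine F6. This is formylated at once with acetic formic anhydride and pyridine at −10 → 0 °C and comes back to the route at 14.

Further compounds
F1 | step 4 | rac-4-{[3,4-bis(benzyloxy)phenyl](4-methoxyphenyl)methyl}-5-(hydroxymethyl)-1,3-dihydro-2H-imidazol-2-one | COc1ccc(cc1)C(C1=C(CO)NC(=O)N1)c1ccc(OCc2ccccc2)c(OCc2ccccc2)c1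
F2 | step 4 | rac-6,7-bis(benzyloxy)-4-(4-methoxyphenyl)-1,3,4,9-tetrahydro-2H-naphtho[2,3-d]imidazol-2-one | COc1ccc(cc1)C1C2=C(NC(=O)N2)Cc2cc(OCc3ccccc3)c(OCc3ccccc3)cc12
F3 | step 2 | 4-(4-methoxybenzoyl)-1,3-dihydro-2H-imidazol-2-one | COc1ccc(cc1)C(=O)C1=CNC(=O)N1
F4 | step 2 | [3,4-bis(benzyloxy)phenyl]magnesium bromide | Br[Mg]c1ccc(OCc2ccccc2)c(OCc2ccccc2)c1
F5 | step 2 | rac-4-{[3,4-bis(benzyloxy)phenyl](hydroxy)(4-methoxyphenyl)methyl}-1,3-dihydro-2H-imidazol-2-one | COc1ccc(cc1)C(O)(C1=CNC(=O)N1)c1ccc(OCc2ccccc2)c(OCc2ccccc2)c1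
F6 | step 5 | 6,7-bis(benzyloxy)-1-(4-methoxyphenyl)naphthalene-2,3-diamine | COc1ccc(cc1)-c1c(N)c(N)cc2cc(OCc3ccccc3)c(OCc3ccccc3)cc12
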